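**Plan**
Cuts: first the S–S bond, which halves the symmetrical dimer. Then the C10'–S bond, leading back to a primary alcohol. Then, after a C1'=C2' alkene is added retrosynthetically, the C4–C5 and C6–O1 bonds of the 2-pyranone ring.
Enabling feature: ring atoms O1, C2 (lactone carbonyl), C3 (OMe) and C4 (OMe) are the carboxyl group, Cα and Cβ of (Z)-2,3-dimethoxyacrylic acid. Its only vinylic hydrogen sits on C4, cis to the carboxyl group, and C5 (Me) and C6 (chain) are the two carbons of an internal alkyne.
Forward order: the acid (steps 1–2) and an E-1,3-enyne carrying the C10 chain (steps 3–5) are made separately. Step 6 closes the only ring type by rhodium-catalysed oxidative C–H/O–H annulation.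
The alkene is then saturated, oxygen at C10' is exchanged for sulfur, and two halves are joined by thiol oxidation in the last step.
Stereochemistry: the target has no stereocentre and no alkene geometry. The Z enol ether (thermodynamic preference) only places C4–H next to the carboxylate, and the E alkene (syn hydrozirconation) is only a regiochemical handle that is later reduced.

Key step: step 6

Assumption: O-methylation of the formyl-ester enolate is taken to give mainly the Z enol ether (β-methoxy group anti to the ester), and any E isomer is removed by chromatography at the ester stage.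

Step 1
Reactants: 1 methyl methoxyacetate; 2 methyl formate
Product: 4 methyl (Z)-2,3-dimethoxyacrylate, via sodium enolate 3 (not isolated)
Conditions: NaH, HCO2Me (excess), THF, 0 °C → rt; then Me2SO4, DMF, 0 °C → rt
Reagents that add atoms: dimethyl sulfate, COS(=O)(=O)OC
Why: A crossed Claisen condensation with the non-enolisable and more electrophilic methyl formate should formylate the ester enolate, and the hard electrophile dimethyl sulfate in a dipolar aprotic medium should methylate the ambident enolate on oxygen, the Z isomer being favoured because it keeps the β-methoxy group away from the ester as in related β-methoxyacrylates.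

Step 2
Reactants: 4 methyl (Z)-2,3-dimethoxyacrylate
Product: 6 (Z)-2,3-dimethoxyacrylic acid, via lithium carboxylate 5 (not isolated)
Conditions: LiOH, THF/H2O, 0 °C → rt; then 1 M HCl to pH 3, 0 °C
Reagents that add atoms: lithium hydroxide, [Li+].[OH-]
Why: Saponification of the unhindered methyl ester by acyl–oxygen cleavage should outrun attack at the donor-deactivated β-carbon, and brief cold acidification should release the acid without hydrolysing the enol ether or changing its geometry.

Step 3
Reactants: 7 dec-9-yn-1-ol
Product: 8 tert-butyl(dec-9-yn-1-yloxy)dimethylsilane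
Conditions: TBSCl, imidazole, CH2Cl2, 0 °C → rt
Reagents that add atoms: tert-butyldimethylsilyl chloride, CC(C)(C)[Si](C)(C)Cl
Why: Imidazole-promoted silylation of a primary alcohol is routine and masks the hydroxyl group against Cp2Zr(H)Cl and the later oxidative coupling.

Step 4
Reactants: 8 tert-butyl(dec-9-yn-1-yloxy)dimethylsilane
Product: 10 tert-butyl{[(9E)-10-iododec-9-en-1-yl]oxy}dimethylsilane, via alkenylzirconocene chloride 9 (not isolated)
Conditions: Cp2Zr(H)Cl, THF, rt, dark; then I2, THF, 0 °C
Reagents that add atoms: iodine, [I][I]
Why: Hydrozirconation adds Zr–H syn across the terminal alkyne with zirconium at the unhindered terminus, and iodinolysis of the C–Zr bond proceeds with retention, so the E alkenyl iodide should result.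

Step 5
Reactants: 10 tert-butyl{[(9E)-10-iododec-9-en-1-yl]oxy}dimethylsilane; 11 propyne
Product: 12 tert-butyl(dimethyl){[(9E)-tridec-9-en-11-yn-1-yl]oxy}silane
Conditions: propyne (excess, condensed), PdCl2(PPh3)2 (3 mol %), CuI (6 mol %), Et3N, THF, −78 °C → rt, closed flask
Reagents that add atoms: none
Why: Sonogashira coupling of an alkenyl iodide with a terminal alkyne runs at or below room temperature with retention of the alkene geometry and leaves the silyl ether untouched.

Step 6
Reactants: 6 (Z)-2,3-dimethoxyacrylic acid; 12 tert-butyl(dimethyl){[(9E)-tridec-9-en-11-yn-1-yl]oxy}silane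
Product: 13 6-[(1E)-10-{[tert-butyl(dimethyl)silyl]oxy}dec-1-en-1-yl]-3,4-dimethoxy-5-methyl-2H-pyran-2-one
Conditions: 6 (1.3 equiv), [Cp*RhCl2]2 (2.5 mol %), Cu(OAc)2 (2.1 equiv), t-AmOH, 100 °C, N2
Reagents that add atoms: none
Why: Proposed new method: carboxylate exchange on Cp*Rh(OAc)2 (trivalent rhodium, formed in situ from [Cp*RhCl2]2 and Cu(OAc)2) followed by concerted metalation–deprotonation of the C4–H bond, the only vinylic C–H of 6 and cis to the carboxylate in the Z isomer, should give a five-membered rhodacycle, helped by the β-methoxy group that acidifies this C–H bond and by the α-methoxy group that enriches the carbon. The alkyne of 12 then inserts into the Rh–C bond, forming C4–C5 and a seven-membered oxarhodacycle, and C–O reductive elimination forms C6–O1, so the one new ring, the six-membered lactone, closes as a formal [4+2] oxidative annulation (O1, C2, C3 and C4 from the acid, C5 and C6 from the alkyne), after which two equivalents of Cu(OAc)2 return monovalent rhodium to the trivalent state. The closest known reaction type is the rhodium- or ruthenium-catalysed oxidative annulation of alkyl- and aryl-substituted acrylic acids with internal alkynes to 2-pyranones, in which neither a 2,3-dialkoxyacrylic acid nor a 1,3-enyne has been shown. The selectivity needed is regiochemical (methyl at C5, chain at C6) and is secured by the alkenyl group of 12, which stabilises the rhodium-bound carbon by conjugation just as in the enyne annulations of anilides and enamides that place the alkenyl group next to nitrogen, while the small methyl terminus accepts the new C–C bond beside the C4 methoxy group. Alkynes insert much faster than an unactivated 1,2-disubstituted alkene, so C1'=C2' and its E geometry should persist, and no stereocentre is created. The primary silyl ether should tolerate the acetic acid formed in the non-nucleophilic tertiary alcohol solvent.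

Step 7
Reactants: 13 6-[(1E)-10-{[tert-butyl(dimethyl)silyl]oxy}dec-1-en-1-yl]-3,4-dimethoxy-5-methyl-2H-pyran-2-one
Product: 14 6-(10-{[tert-butyl(dimethyl)silyl]oxy}decyl)-3,4-dimethoxy-5-methyl-2H-pyran-2-one
Conditions: 2-nitrobenzenesulfonyl hydrazide (excess, in portions), Et3N, CH2Cl2, rt
Reagents that add atoms: none
Why: Diimide reduction transfers two hydrogens in a concerted syn manner to the accessible 1,2-disubstituted C1'=C2' alkene, whereas the fully substituted and polarised double bonds of the pyranone ring should not react and no hydrogenation metal is present that could touch the ring.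

Step 8
Reactants: 14 6-(10-{[tert-butyl(dimethyl)silyl]oxy}decyl)-3,4-dimethoxy-5-methyl-2H-pyran-2-one
Product: 15 6-(10-hydroxydecyl)-3,4-dimethoxy-5-methyl-2H-pyran-2-one
Conditions: HF·pyridine, THF/pyridine, 0 °C → rt
Reagents that add atoms: none
Why: Fluoride-driven cleavage of the Si–O bond under weakly acidic conditions frees the primary alcohol without exposing the lactone to base.

Step 9
Reactants: 15 6-(10-hydroxydecyl)-3,4-dimethoxy-5-methyl-2H-pyran-2-one
Product: 16 S-[10-(4,5-dimethoxy-3-methyl-6-oxo-6H-pyran-2-yl)decyl] ethanethioate
Conditions: PPh3, DIAD, AcSH, THF, 0 °C → rt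
Reagents that add atoms: thioacetic acid, CC(=O)S
Why: In the Mitsunobu reaction an unhindered primary alcohol and the acidic, soft pronucleophile thioacetic acid form the C–S bond by SN2 displacement of the oxyphosphonium group under essentially neutral conditions.

Step 10
Reactants: 16 S-[10-(4,5-dimethoxy-3-methyl-6-oxo-6H-pyran-2-yl)decyl] ethanethioate (two molecules)
Product: 18 lehualide K, via thiol 17 (not isolated)
Conditions: K2CO3 (2 equiv), degassed MeOH, 0 °C; then I2, MeOH/CH2Cl2, 0 °C → rt
Reagents that add atoms: none
Why: Thioester methanolysis is far faster than attack on the electron-rich, fully substituted lactone, and iodine oxidation of the thiol in the same flask gives the symmetrical disulfide while the ring offers no free C–H position for iodination.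

**Compound list**
1 | methyl methoxyacetate | COCC(=O)OC | starting material
2 | methyl formate | COC=O | starting material
3 | sodium 2,3-dimethoxy-3-oxoprop-1-en-1-olate (configurationally labile, not isolated) | [Na+].[O-]C=C(OC)C(=O)OC | intermediate
4 | methyl (Z)-2,3-dimethoxyacrylate | CO/C=C(\OC)C(=O)OC | intermediate
5 | lithium (Z)-2,3-dimethoxyacrylate (not isolated) | [Li+].CO/C=C(\OC)C([O-])=O | intermediate
6 | (Z)-2,3-dimethoxyacrylic acid | CO/C=C(\OC)C(O)=O | intermediate
7 | dec-9-yn-1-ol | OCCCCCCCCC#C | starting material
8 | tert-butyl(dec-9-yn-1-yloxy)dimethylsilane | C#CCCCCCCCCO[Si](C)(C)C(C)(C)C | intermediate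
9 | chlorobis(cyclopentadienyl)[(1E)-10-{[tert-butyl(dimethyl)silyl]oxy}dec-1-en-1-yl]zirconium (not isolated; cyclopentadienyl rings written σ-bonded in the SMILES) | CC(C)(C)[Si](C)(C)OCCCCCCCC/C=C/[Zr](Cl)(C1C=CC=C1)C1C=CC=C1 | intermediate
10 | tert-butyl{[(9E)-10-iododec-9-en-1-yl]oxy}dimethylsilane | I/C=C/CCCCCCCCO[Si](C)(C)C(C)(C)C | intermediate
11 | propyne | CC#C | starting material
12 | tert-butyl(dimethyl){[(9E)-tridec-9-en-11-yn-1-yl]oxy}silane | CC#C/C=C/CCCCCCCCO[Si](C)(C)C(C)(C)C | intermediate
13 | 6-[(1E)-10-{[tert-butyl(dimethyl)silyl]oxy}dec-1-en-1-yl]-3,4-dimethoxy-5-methyl-2H-pyran-2-one | COc1c(C)c(/C=C/CCCCCCCCO[Si](C)(C)C(C)(C)C)oc(=O)c1OC | intermediate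
14 | 6-(10-{[tert-butyl(dimethyl)silyl]oxy}decyl)-3,4-dimethoxy-5-methyl-2H-pyran-2-one | COc1c(C)c(CCCCCCCCCCO[Si](C)(C)C(C)(C)C)oc(=O)c1OC | intermediate
15 | 6-(10-hydroxydecyl)-3,4-dimethoxy-5-methyl-2H-pyran-2-one | COc1c(C)c(CCCCCCCCCCO)oc(=O)c1OC | intermediate
16 | S-[10-(4,5-dimethoxy-3-methyl-6-oxo-6H-pyran-2-yl)decyl] ethanethioate | COc1c(C)c(CCCCCCCCCCSC(C)=O)oc(=O)c1OC | intermediate
17 | 3,4-dimethoxy-5-methyl-6-(10-sulfanyldecyl)-2H-pyran-2-one (not isolated) | COc1c(C)c(CCCCCCCCCCS)oc(=O)c1OC | intermediate
18 | lehualide K, 6,6'-[disulfanediylbis(decane-10,1-diyl)]bis(3,4-dimethoxy-5-methyl-2H-pyran-2-one) | COc1c(C)c(CCCCCCCCCCSSCCCCCCCCCCc2oc(=O)c(OC)c(OC)c2C)oc(=O)c1OC | target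

**Totals**
Total step count: 10.
Longest linear sequence: 8 steps (7 → 8 → 10 → 12 → 13 → 14 → 15 → 16 → 18). The acid branch (1 → 4 → 6) joins at step 6.

**Steps most likely to fail**

1. Step 6 (bears the label).
   - What may go wrong: decarboxylation of the electron-rich acid or failure of its C–H metalation before the alkyne is engaged. The enyne may also oligomerise at the temperature needed, or the alkyne insertion may lose its regiochemical bias.
   - Fallback: known chemistry in which the ring is built by lactonisation of a 3,5-dioxo ester instead of by C–H annulation. It sets out from 1 and comes back at 16.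
   - Deprotonation of 1 with LiN(iPr)2 (THF, −78 °C) and C-acylation with propanoyl chloride should give methyl 2-methoxy-3-oxopentanoate F1. Double deprotonation (NaH, then n-BuLi, THF, 0 °C) and acylation at C4 with commercial methyl undec-10-enoate should give methyl 2-methoxy-4-methyl-3,5-dioxopentadec-14-enoate F2. DBU in hot toluene should close the enol lactone to 6-(dec-9-en-1-yl)-4-hydroxy-3-methoxy-5-methyl-2H-pyran-2-one F3.
   - Me2SO4 and K2CO3 in acetone, conditions known to favour methylation at the 4-oxygen over the lactone carbonyl oxygen, should give 6-(dec-9-en-1-yl)-3,4-dimethoxy-5-methyl-2H-pyran-2-one F4. Radical anti-Markovnikov addition of thioacetic acid to the terminal alkene (AIBN, toluene, 80 °C) then gives 16.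

2. Step 10.
   - What may go wrong: opening of the lactone by methoxide or attack of the thiolate on the ring during S-deacetylation, and incomplete coupling or over-oxidation at sulfur.
   - Fallback: sulfur is carried as a trityl thioether that iodine converts directly to the disulfide, so no basic deprotection is needed. It sets out from 15 and comes back at 18.
   - Appel-type iodination of 15 (I2, PPh3, imidazole, CH2Cl2) should give 6-(10-iododecyl)-3,4-dimethoxy-5-methyl-2H-pyran-2-one F5. S-Alkylation of triphenylmethanethiol (K2CO3, DMF, rt) should give 3,4-dimethoxy-5-methyl-6-[10-(tritylsulfanyl)decyl]-2H-pyran-2-one F6. Iodine in CH2Cl2/MeOH then effects oxidative detritylation with S–S bond formation, as practised on S-trityl cysteine residues, to give 18.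

3. Step 1.
   - What may go wrong: competing C-methylation of the ambident enolate, self-condensation of the methoxyacetate, and poor control of the enol ether geometry. The last would deprive step 6 of the only isomer that can be metalated.
   - Fallback: thermodynamically controlled elimination from an acetal instead of kinetic enolate alkylation. It sets out from 3 and comes back at 4.
   - Enolate 3, generated as in step 1, is neutralised with HCl in MeOH to methyl 2-methoxy-3-oxopropanoate F7. With HC(OMe)3 and catalytic H2SO4 in MeOH this should give methyl 2,3,3-trimethoxypropanoate F8. Acid-catalysed loss of methanol (catalytic p-TsOH, heating with distillation of MeOH), the reaction type used to turn 3,3-dimethoxypropanoates into β-methoxyacrylates, proceeds under equilibrating conditions and should deliver the more stable Z enol ether 4.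

**Further compounds**
F1 | step 6 | methyl 2-methoxy-3-oxopentanoate | CCC(=O)C(OC)C(=O)OC
F2 | step 6 | methyl 2-methoxy-4-methyl-3,5-dioxopentadec-14-enoate | C=CCCCCCCCCC(=O)C(C)C(=O)C(OC)C(=O)OC
F3 | step 6 | 6-(dec-9-en-1-yl)-4-hydroxy-3-methoxy-5-methyl-2H-pyran-2-one | COc1c(O)c(C)c(CCCCCCCCC=C)oc1=O
F4 | step 6 | 6-(dec-9-en-1-yl)-3,4-dimethoxy-5-methyl-2H-pyran-2-one | COc1c(C)c(CCCCCCCCC=C)oc(=O)c1OC
F5 | step 10 | 6-(10-iododecyl)-3,4-dimethoxy-5-methyl-2H-pyran-2-one | COc1c(C)c(CCCCCCCCCCI)oc(=O)c1OC
F6 | step 10 | 3,4-dimethoxy-5-methyl-6-[10-(tritylsulfanyl)decyl]-2H-pyran-2-one | COc1c(C)c(CCCCCCCCCCSC(c2ccccc2)(c2ccccc2)c2ccccc2)oc(=O)c1OC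
F7 | step 1 | methyl 2-methoxy-3-oxopropanoate | COC(C=O)C(=O)OC
F8 | step 1 | methyl 2,3,3-trimethoxypropanoate | COC(OC)C(OC)C(=O)OC
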